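The synthesis rests on cutting the lactone ring (O5, C1–C5) at C4–C5 and O5–C1. That ring has a triketide pattern: oxygenated C3 flanked by methyl-bearing C2 and C4, with the C2 methyl, O3, the C4 methyl and the C6 branch on C5 all cis. It can therefore be assembled flat, as an enol, and shaped afterwards by its own substituents. One operation, a γ-selective Mukaiyama aldol of the bis(trimethylsilyl) dienolate of methyl 2-methyl-3-oxopentanoate followed by lactonisation, brings in every ring atom, both methyls and the C5 centre. Its partner is a C5–C9 aldehyde from an Evans aldol on lactaldehyde, with O7 as tert-butyldimethylsilyl and O8 as triethylsilyl ether.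

Key step: step 8

Remarks on the chemistry
- **Numbering (assumption).** C1 is the lactone carbonyl, C2–C5 the other lactone carbons and O5 the lactone oxygen. C6–C8 are the remaining pyran carbons and C9 is the methyl on C8. O4 is the ether oxygen between C4 and C8; O3 and O7 sit on C3 and C7.
- **Target configuration.** The target is 2R,3S,4R,5S,6R,7R,8S with an E side chain. The rings are trans-fused. On the pyran the C4 methyl is axial, while the C6 methyl, O7 and C9 are equatorial.
- **Starting stereochemistry.** The (R)-auxiliary paired with (S)-lactate gives 6R,7R,8S, which maps onto the target. C8 is later erased and set again.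
- **O7 protection.** O7 is a silyl ether, not a benzyl ether, for three reasons.
  - A benzyl ether is awkward to put on an aldol imide.
  - A benzyl ether would not survive the enol hydrogenation.
  - The required 5,7-syn product runs against the 1,3-anti polar bias of a β-alkoxy aldehyde, and a bulky silyl ether weakens that bias.
- **C4 oxygenation.** C4 is not oxygenated through a C1–C4 dienolate or dienol ether. Such 2H-pyran-type species break the C5–O5 bond and open to dienoic acids. Instead C2 is blocked with chlorine, so that only a cross-conjugated C3=C4 enol ether can form.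
- **Order of ring closure and reduction.** The pyran is closed before C2 and C3 are reduced.
  - No O3 hydroxyl then competes in the C8 oxidation.
  - The free γ-hydroxy β-keto lactone, which could rearrange to a tetronic acid, is short-lived.
  - The angular C4 methyl then steers the hydrogenation.
- **Side chain.** O7 is acylated while C3 is still a ketone, so O7 is the only hydroxyl present. The acyl group is a phosphonoacetate, which survives both reductions, and the enone is made last.

Step 1
Reactants: 1 ethyl (S)-lactate
Product: 2 ethyl (S)-2-(triethylsilyloxy)propanoate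
Conditions: Et3SiCl, imidazole, CH2Cl2, 0 °C → rt
Reagents that add atoms: chlorotriethylsilane, CC[Si](Cl)(CC)CC
Why: Routine silyl ether protection of a secondary alcohol that leaves the stereocentre untouched, the labile triethylsilyl group being chosen so that O8 can later be freed beside a tert-butyldimethylsilyl ether.

Step 2
Reactants: 2 ethyl (S)-2-(triethylsilyloxy)propanoate
Product: 3 (S)-2-(triethylsilyloxy)propanal
Conditions: i-Bu2AlH, CH2Cl2, −78 °C; aqueous work-up
Reagents that add atoms: none
Why: Partial ester reduction with i-Bu2AlH stops at the aluminium hemiacetal at low temperature and should give the α-silyloxy aldehyde without racemisation if it is used at once.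

Step 3
Reactants: 3 (S)-2-(triethylsilyloxy)propanal; 4 (R)-4-benzyl-3-propionyloxazolidin-2-one
Product: 6 (R)-4-benzyl-3-[(2R,3R,4S)-3-hydroxy-2-methyl-4-(triethylsilyloxy)pentanoyl]oxazolidin-2-one, via Z-boron enolate 5 (not isolated)
Conditions: n-Bu2BOTf, Et3N, CH2Cl2, −78 → 0 °C; 3, −78 → 0 °C; H2O2, MeOH, pH 7 buffer, 0 °C
Reagents that add atoms: di-n-butylboron triflate, CCCCB(CCCC)OS(=O)(=O)C(F)(F)F (its boron is carried only by 5 and is lost on work-up)
Why: Evans syn aldol reaction in which the Z-boron enolate reacts through a closed chair and the (R)-benzyl auxiliary sets C6 and C7 (6,7-syn), the 7,8-anti outcome also being the one a Z-enolate prefers with an α-oxygenated aldehyde (matched pair).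

Step 4
Reactants: 6 aldol adduct
Product: 7 (R)-4-benzyl-3-[(2R,3R,4S)-3-(tert-butyldimethylsilyloxy)-2-methyl-4-(triethylsilyloxy)pentanoyl]oxazolidin-2-one
Conditions: TBSOTf, 2,6-lutidine, CH2Cl2, −78 → 0 °C
Reagents that add atoms: tert-butyldimethylsilyl triflate, CC(C)(C)[Si](C)(C)OS(=O)(=O)C(F)(F)F
Why: Silyl triflate and lutidine silylation caps an aldol hydroxyl without retro-aldol cleavage or auxiliary migration and installs the bulky O7 group wanted in step 8.

Step 5
Reactants: 7 silylated imide
Product: 8 (2S,3R,4S)-3-(tert-butyldimethylsilyloxy)-2-methyl-4-(triethylsilyloxy)pentan-1-ol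
Conditions: LiBH4, MeOH (1 equiv), THF, 0 °C
Reagents that add atoms: none
Why: Reductive removal of the oxazolidinone (imide reduction with LiBH4) attacks the exocyclic carbonyl, spares both silyl ethers and does not touch C6.

Step 6
Reactants: 8 primary alcohol
Product: 9 (2R,3R,4S)-3-(tert-butyldimethylsilyloxy)-2-methyl-4-(triethylsilyloxy)pentanal (C5–C9 aldehyde)
Conditions: TEMPO (cat.), PhI(OAc)2, CH2Cl2, rt
Reagents that add atoms: none
Why: Nitroxyl-catalysed oxidation of a primary alcohol stops at the aldehyde under base-free conditions, so the α-centre C6 should keep its configuration.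

Step 7
Reactants: 10 methyl 2-methyl-3-oxopentanoate
Product: 11 1-methoxy-2-methyl-1,3-bis(trimethylsilyloxy)penta-1,3-diene (geometric isomers)
Conditions: TMSOTf (2.3 equiv), Et3N (2.6 equiv), Et2O, 0 °C → rt
Reagents that add atoms: trimethylsilyl triflate, C[Si](C)(C)OS(=O)(=O)C(F)(F)F
Why: Double soft enolisation and O-silylation of a β-keto ester gives the 1,3-bis(silyloxy)diene, the neutral equivalent of the dianion, and its double-bond geometry does not matter because C2 and C4 are set later.

Step 8
Reactants: 9 C5–C9 aldehyde; 11 bis(silyl) dienolate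
Product: 13 4-hydroxy-3,5-dimethyl-5,6-dihydro-2H-pyran-2-one bearing on C5 (S; O5 syn to the C6 methyl) the C6–C9 chain of 9 (C4 epimers), via hydroxy keto ester 12 (not isolated)
Conditions: BF3·OEt2, CH2Cl2, −78 °C; aq. NaHCO3; crude 12, K2CO3, MeOH, 0 °C → rt; aq. KHSO4 (pH 3–4), 0 °C
Reagents that add atoms: none
Why: Monodentate BF3 activates the aldehyde and the dienolate attacks through its γ-carbon (future C4) in an open transition state to give, after loss of silicon, the δ-hydroxy β-keto ester 12; carbonate in methanol then lets O5 add to the C1 ester carbonyl and expel methoxide (6-exo-trig acyl substitution), and the ring rests as its acidic C2=C3 enol. The closest known chemistry is the vinylogous Mukaiyama aldol of 1,3-bis(silyloxy)dienes of β-keto esters with aldehydes and the base-induced closure of the adducts to 4-hydroxy-5,6-dihydropyran-2-ones. The one lasting new stereocentre, C5, is controlled by the methyl-bearing C6 in the Felkin–Anh sense, that is, attack anti to the C7 branch, which places O5 syn to the C6 methyl. Two selectivities are needed: γ over α attack, secured by the larger terminal orbital coefficient and by the methyl on the α-carbon C2, and Felkin over 1,3-anti polar control, which oppose each other in this 6,7-syn aldehyde. The substrate is built to favour Felkin control, since O7 is a bulky and weakly polarising silyl ether that enlarges the antiperiplanar group, BF3 cannot chelate, and the nucleophilic carbon carries a methyl group, which raises steric control in open transition states. C2 and C4 arise as mixtures, which is harmless because C2 is flat in the enol and C4 is flattened in step 10.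

Step 9
Reactants: 13 enol lactone
Product: 14 2-chloro derivative of 13: 3-chloro-3,5-dimethyldihydropyran-2,4-dione with the same C5 substituent (epimers at C2 and C4)
Conditions: NCS, CH2Cl2, 0 °C → rt
Reagents that add atoms: N-chlorosuccinimide, O=C1CCC(=O)N1Cl
Why: Electrophilic α-chlorination of a 2-substituted 1,3-dicarbonyl enol makes C2 quaternary, so that the C3 ketone can enolise only towards C4 and no ring-opening C1–C4 dienolate can arise, both C2 epimers being equally useful.

Step 10
Reactants: 14 chloro dione
Product: 15 C3=C4 trimethylsilyl enol ether of 14 (3-chloro-3,5-dimethyl-4-(trimethylsilyloxy)-3,6-dihydro-2H-pyran-2-one with the same C5 substituent; C2 epimers)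
Conditions: TMSOTf, Et3N, CH2Cl2, −20 → 0 °C
Reagents that add atoms: trimethylsilyl triflate, C[Si](C)(C)OS(=O)(=O)C(F)(F)F
Why: Soft enolisation with a silyl triflate and an amine removes the only α-hydrogen left (on C4) without a free enolate, so both C4 epimers converge on one tetrasubstituted silyl enol ether.

Step 11
Reactants: 15 silyl enol ether
Product: 17 C4,C8-diol: 2-chloro-3-oxo lactone with a tertiary C4 hydroxyl trans to the C6 branch, O7 still TBS-protected and O8 free, via silyloxy epoxide 16 (not isolated)
Conditions: dimethyldioxirane, acetone/CH2Cl2, −40 → 0 °C; then HF·pyridine, pyridine, THF, 0 °C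
Reagents that add atoms: dimethyldioxirane, CC1(C)OO1
Why: Rubottom oxidation in which the dioxirane epoxidises the electron-rich C3=C4 bond on the face opposite the branched C5 substituent (held out of plane by A(1,2) strain with the C4 methyl), so that O4 should end trans to C6, after which buffered fluoride opens the silyloxy epoxide and removes the trimethylsilyl and triethylsilyl groups but not the hindered O7 silyl ether.

Step 12
Reactants: 17 diol
Product: 18 C8 methyl ketone with free C4 hydroxyl (in equilibrium with its hemiketal)
Conditions: Dess–Martin periodinane, CH2Cl2, rt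
Reagents that add atoms: none
Why: Dess–Martin oxidation converts the only secondary alcohol into the ketone under neutral conditions, the tertiary C4 hydroxyl being inert and C7 next to the new ketone not being exposed to base.

Step 13
Reactants: 18 hydroxy ketone
Product: 20 trans-fused bicyclic chloro keto lactone with closed pyran (8S; C9 equatorial; O7 TBS), via cyclic hemiketal 19 (not isolated)
Conditions: Et3SiH, TMSOTf, CH2Cl2, −78 → −20 °C; aq. NaHCO3
Reagents that add atoms: none
Why: Reductive etherification, as in the silane reduction of methyl hemiketals to β-C-glycosides, ionises the hemiketal to the C8 oxocarbenium ion of the trans-fused half-chair and delivers hydride along the axial trajectory (syn to the axial C4 methyl), which sets 8S with C9 equatorial, while the C3 ketone between two quaternary carbons is too hindered and electron-poor to react.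

Step 14
Reactants: 20 bicyclic silyl ether
Product: 21 bicyclic chloro keto lactone with free C7 hydroxyl
Conditions: HF·pyridine, THF, 0 °C → rt
Reagents that add atoms: none
Why: Fluoride-induced desilylation under acidic conditions frees O7 without exposing the non-enolisable but nucleophile-sensitive chloro keto lactone to base.

Step 15
Reactants: 21 C7 alcohol; 22 diethylphosphonoacetic acid
Product: 23 C7 diethylphosphonoacetate of 21
Conditions: EDC·HCl, DMAP (cat.), CH2Cl2, 0 °C → rt
Reagents that add atoms: none
Why: Carbodiimide (Steglich-type) esterification needs no O3/O7 selectivity because O7 is the only hydroxyl at this stage, and the phosphonoacetate, unlike an enone ester, survives the two reductions that follow.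

Step 16
Reactants: 23 chloro keto lactone phosphonoacetate
Product: 24 bicyclic C2=C3 enol lactone (4-hydroxy-3-methyl-5,6-dihydropyran-2-one fused to the pyran) with the C7 phosphonoacetate
Conditions: Zn dust, AcOH, THF, 0 °C → rt
Reagents that add atoms: none
Why: Reductive dehalogenation of an α-chloro 1,3-dicarbonyl compound through its zinc enolate removes the blocking group and returns the enol, which can no longer open or rearrange because C4 is quaternary and O4 is an ether.

Step 17
Reactants: 24 bicyclic enol lactone
Product: 25 (2R,3S)-3-hydroxy-2-methyl lactone with the complete botcinin core and the C7 phosphonoacetate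
Conditions: H2 (60 bar), Raney Ni (washed neutral), EtOAc, rt
Reagents that add atoms: none
Why: Heterogeneous syn-hydrogenation of a 4-hydroxy-5,6-dihydropyran-2-one (the all-cis reduction known for this lactone class) should add both hydrogens from the O4/H5 face because the axial C4 methyl shields the other one, leaving the C2 methyl and O3 cis to the C4 methyl and to C6.

Step 18
Reactants: 26 hexanal
Product: 27 2-oxohexanal
Conditions: SeO2, 1,4-dioxane, H2O, 90 °C; distillation
Reagents that add atoms: selenium dioxide, O=[Se]=O
Why: Riley oxidation converts the only α-methylene group of the aldehyde into a ketone, so no regiochemical question arises.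

Step 19
Reactants: 25 core phosphonoacetate; 27 2-oxohexanal
Product: 28 botcinin I
Conditions: LiCl, i-Pr2NEt, MeCN, 0 °C → rt
Reagents that add atoms: none
Why: Horner–Wadsworth–Emmons olefination under Masamune–Roush conditions deprotonates only the lithium-chelated phosphonoacetate with an amine far too weak to enolise the lactone at C2, and the aldehyde carbonyl of 27 reacts in preference to its ketone to give the E-enoate.

Compound list
1 | ethyl (S)-lactate | CCOC(=O)[C@H](C)O | starting material
2 | ethyl (S)-2-(triethylsilyloxy)propanoate | CCOC(=O)[C@H](C)O[Si](CC)(CC)CC | intermediate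
3 | (S)-2-(triethylsilyloxy)propanal | O=C[C@H](C)O[Si](CC)(CC)CC | intermediate
4 | (R)-4-benzyl-3-propionyloxazolidin-2-one | CCC(=O)N1[C@H](Cc2ccccc2)COC1=O | starting material
5 | Z-di-n-butylboron enolate of 4 | C/C=C(\OB(CCCC)CCCC)N1[C@H](Cc2ccccc2)COC1=O | intermediate
6 | (R)-4-benzyl-3-[(2R,3R,4S)-3-hydroxy-2-methyl-4-(triethylsilyloxy)pentanoyl]oxazolidin-2-one | O=C([C@H](C)[C@@H](O)[C@H](C)O[Si](CC)(CC)CC)N1[C@H](Cc2ccccc2)COC1=O | intermediate
7 | O7 tert-butyldimethylsilyl ether of 6 | O=C([C@H](C)[C@@H](O[Si](C)(C)C(C)(C)C)[C@H](C)O[Si](CC)(CC)CC)N1[C@H](Cc2ccccc2)COC1=O | intermediate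
8 | (2S,3R,4S)-3-(tert-butyldimethylsilyloxy)-2-methyl-4-(triethylsilyloxy)pentan-1-ol | OC[C@H](C)[C@@H](O[Si](C)(C)C(C)(C)C)[C@H](C)O[Si](CC)(CC)CC | intermediate
9 | (2R,3R,4S)-3-(tert-butyldimethylsilyloxy)-2-methyl-4-(triethylsilyloxy)pentanal (C5–C9 aldehyde) | O=C[C@H](C)[C@@H](O[Si](C)(C)C(C)(C)C)[C@H](C)O[Si](CC)(CC)CC | intermediate
10 | methyl 2-methyl-3-oxopentanoate (racemic) | CCC(=O)C(C)C(=O)OC | starting material
11 | 1-methoxy-2-methyl-1,3-bis(trimethylsilyloxy)penta-1,3-diene (geometric isomers) | COC(O[Si](C)(C)C)=C(C)C(O[Si](C)(C)C)=CC | intermediate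
12 | methyl 5-hydroxy-2,4,6-trimethyl-3-oxo-7-(tert-butyldimethylsilyloxy)-8-(triethylsilyloxy)nonanoate; 5,6-syn, 6,7-syn, 7,8-anti; C2 and C4 epimers | COC(=O)C(C)C(=O)C(C)[C@@H](O)[C@H](C)[C@@H](O[Si](C)(C)C(C)(C)C)[C@H](C)O[Si](CC)(CC)CC | intermediate
13 | 4-hydroxy-3,5-dimethyl-5,6-dihydro-2H-pyran-2-one with the C6–C9 chain on C5 (5S; C4 epimers) | CC1=C(O)C(C)[C@@H](OC1=O)[C@H](C)[C@@H](O[Si](C)(C)C(C)(C)C)[C@H](C)O[Si](CC)(CC)CC | intermediate
14 | 2-chloro dione from 13 (C2 and C4 epimers) | CC1(Cl)C(=O)C(C)[C@@H](OC1=O)[C@H](C)[C@@H](O[Si](C)(C)C(C)(C)C)[C@H](C)O[Si](CC)(CC)CC | intermediate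
15 | C3=C4 trimethylsilyl enol ether of 14 (C2 epimers) | CC1(Cl)C(O[Si](C)(C)C)=C(C)[C@@H](OC1=O)[C@H](C)[C@@H](O[Si](C)(C)C(C)(C)C)[C@H](C)O[Si](CC)(CC)CC | intermediate
16 | C3,C4 silyloxy epoxide of 15, oxygen trans to the C6 branch | CC1(Cl)[C@@]2(O[Si](C)(C)C)O[C@@]2(C)[C@@H](OC1=O)[C@H](C)[C@@H](O[Si](C)(C)C(C)(C)C)[C@H](C)O[Si](CC)(CC)CC | intermediate
17 | C4,C8-diol (C4 hydroxyl trans to C6; O7 TBS) | CC1(Cl)C(=O)[C@@](C)(O)[C@@H](OC1=O)[C@H](C)[C@@H](O[Si](C)(C)C(C)(C)C)[C@H](C)O | intermediate
18 | C8 methyl ketone with free C4 hydroxyl | CC1(Cl)C(=O)[C@@](C)(O)[C@@H](OC1=O)[C@H](C)[C@@H](O[Si](C)(C)C(C)(C)C)C(C)=O | intermediate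
19 | bicyclic C8 hemiketal of 18 | CC(C)(C)[Si](C)(C)O[C@@H]1[C@@H](C)[C@@H]2OC(=O)C(C)(Cl)C(=O)[C@@]2(C)OC1(C)O | intermediate
20 | trans-fused bicyclic chloro keto lactone, O7 TBS, 8S | CC(C)(C)[Si](C)(C)O[C@@H]1[C@@H](C)[C@@H]2OC(=O)C(C)(Cl)C(=O)[C@@]2(C)O[C@H]1C | intermediate
21 | bicyclic chloro keto lactone with free C7 hydroxyl | O[C@@H]1[C@@H](C)[C@@H]2OC(=O)C(C)(Cl)C(=O)[C@@]2(C)O[C@H]1C | intermediate
22 | diethylphosphonoacetic acid | CCOP(=O)(OCC)CC(=O)O | starting material
23 | C7 diethylphosphonoacetate of 21 | CCOP(=O)(OCC)CC(=O)O[C@@H]1[C@@H](C)[C@@H]2OC(=O)C(C)(Cl)C(=O)[C@@]2(C)O[C@H]1C | intermediate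
24 | bicyclic C2=C3 enol lactone with C7 phosphonoacetate | CCOP(=O)(OCC)CC(=O)O[C@@H]1[C@@H](C)[C@@H]2OC(=O)C(C)=C(O)[C@@]2(C)O[C@H]1C | intermediate
25 | (2R,3S)-hydroxy lactone core with C7 phosphonoacetate | CCOP(=O)(OCC)CC(=O)O[C@@H]1[C@@H](C)[C@@H]2OC(=O)[C@H](C)[C@H](O)[C@@]2(C)O[C@H]1C | intermediate
26 | hexanal | CCCCCC=O | starting material
27 | 2-oxohexanal | CCCCC(=O)C=O | intermediate
28 | botcinin I | CCCCC(=O)/C=C/C(=O)O[C@@H]1[C@@H](C)[C@@H]2OC(=O)[C@H](C)[C@H](O)[C@@]2(C)O[C@H]1C | target

Total step count: 19. Longest linear sequence: 17 steps (steps 1–6, 8–17 and 19).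

Steps most likely to fail

**Step 8.**
- What may go wrong: facial selectivity at the aldehyde may erode because the polar effect of O7 opposes Felkin control. α-Attack or loss of silyl groups under BF3 may also compete.
- Fallback: it sets out from 9 and 4 and comes back at 13. It replaces the open, substrate-controlled transition state by a closed, reagent-controlled one that forms the same two bonds.
- Imide 4 is taken through a syn aldol with propanal (n-Bu2BOTf, Et3N) to (R)-4-benzyl-3-[(2R,3S)-3-hydroxy-2-methylpentanoyl]oxazolidin-2-one F1.
- This is oxidised (SO3·pyridine, DMSO, Et3N) to (R)-4-benzyl-3-[(R)-2-methyl-3-oxopentanoyl]oxazolidin-2-one F2.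
- Its E-boron enolate ((c-C6H11)2BCl, EtNMe2, Et2O, 0 °C) adds through the same γ-carbon to 9 at −78 °C in an anti aldol reaction.
- The C2 centre of the keto imide and the Felkin preference of E-enolates for α-methyl aldehydes should select the same aldehyde face, giving the δ-hydroxy β-keto imide F3.
- K2CO3 in MeOH then closes O5 onto C1 with loss of the auxiliary and gives 13.

**Step 10 (together with step 11, which depends on it).**
- What may go wrong: enolisation at the crowded C4 may be sluggish, or ionisation of the allylic C2–Cl bond of the enol ether may overtake it and lead on to aromatisation to a pyrone.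
- Fallback: it sets out from 14 and comes back at 17, and it bypasses the neutral enol ether.
- Compound 14 is deprotonated with KN(SiMe3)2 in THF at −78 °C, where α′-enolates of α-chloro ketones persist.
- The enolate is oxidised in situ with 2-(phenylsulfonyl)-3-phenyloxaziridine (enolate hydroxylation), again anti to the C5 substituent, to give the C4 carbinol still bearing both silyl ethers F4.
- HF·pyridine/pyridine then frees O8 and gives 17.

**Step 17.**
- What may go wrong: hydrogen uptake may be slow at the tetrasubstituted enol beside quaternary C4. Forcing conditions may cause hydrogenolysis of the allylic C4–O4 bond.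
- Fallback: it sets out from 23, replaces steps 16 and 17, and comes back at 25. It sets the two centres one after the other.
- Zn(BH4)2 (Et2O, −20 °C) reduces the C3 ketone by axial attack from the face away from the axial C4 methyl, giving the C3 equatorial chlorohydrin F5.
- n-Bu3SnH/AIBN (toluene, 80 °C) then removes chlorine through the planar C2 radical. This radical should take its hydrogen atom from the same unhindered face, leaving the C2 methyl cis to O3.

Further compounds
F1 | step 8 | (R)-4-benzyl-3-[(2R,3S)-3-hydroxy-2-methylpentanoyl]oxazolidin-2-one | O=C([C@H](C)[C@@H](O)CC)N1[C@H](Cc2ccccc2)COC1=O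
F2 | step 8 | (R)-4-benzyl-3-[(R)-2-methyl-3-oxopentanoyl]oxazolidin-2-one | O=C([C@H](C)C(=O)CC)N1[C@H](Cc2ccccc2)COC1=O
F3 | step 8 | δ-hydroxy β-keto imide (2,4-anti, 4,5-anti, 5,6-syn) from F2 and 9 | O=C([C@H](C)C(=O)[C@@H](C)[C@@H](O)[C@H](C)[C@@H](O[Si](C)(C)C(C)(C)C)[C@H](C)O[Si](CC)(CC)CC)N1[C@H](Cc2ccccc2)COC1=O
F4 | step 10 | C4 carbinol of 14 with O7 TBS and O8 TES ethers | CC1(Cl)C(=O)[C@@](C)(O)[C@@H](OC1=O)[C@H](C)[C@@H](O[Si](C)(C)C(C)(C)C)[C@H](C)O[Si](CC)(CC)CC
F5 | step 17 | C2-chloro C3-hydroxy lactone (chlorohydrin) with C7 phosphonoacetate | CCOP(=O)(OCC)CC(=O)O[C@@H]1[C@@H](C)[C@@H]2OC(=O)C(C)(Cl)[C@H](O)[C@@]2(C)O[C@H]1C
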